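**Retrosynthetic overview**
1. Target 29 ← C6 ketone 28 by a late ketone reduction that sets C6.
2. 28 ← one-carbon ring expansion (six → seven): C7 of diazoalkane 27 is inserted between C6 and C8 of the trans-hydrindenone 15, which joins core and side chain and sets C7.
3. 15 ← (R)-4-silyloxycyclohexenone 4 by conjugate addition/allylation, ring-closing metathesis, C9 hydroxylation and C10 methylenation; 4 ← cyclohexa-1,3-diene.
4. 27 ← prenal + hydroxyacetone (syn-aldol sets C12/C13), methylenation, directed hydroboration (sets C11), hydrazone.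
5. Ring order: cyclohexane (from 1) → cyclopentene (metathesis) → cycloheptane (ring expansion, last C–C bond-forming step).

Assumption: C1–C15 follow the dictyol numbering (C1/C5 ring fusion, C6 carbinol, C7 bears the side chain C11–C15, C9 acetoxy, C10 exocyclic methylene); chiral catalysts, ligands and auxiliaries are taken in the antipode that gives the drawn isomers.

Step 1
Reactants: 1 cyclohexa-1,3-diene
Product: 2 2,3-dioxabicyclo[2.2.2]oct-5-ene
Conditions: O2, TPP (cat.), hν, CH2Cl2, 0 °C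
Reagents that add atoms: oxygen (O=O)
Why: Singlet-oxygen [4+2] photooxygenation of the cyclic diene gives the meso endoperoxide, so no stereochemical issue arises.

Step 2
Reactants: 2 2,3-dioxabicyclo[2.2.2]oct-5-ene
Product: 4 (R)-4-[(tert-butyldimethylsilyl)oxy]cyclohex-2-en-1-one, via (R)-4-hydroxycyclohex-2-en-1-one 3 (not isolated)
Conditions: cinchona-derived 6′-hydroxy base (5 mol %), CH2Cl2, rt; then TBSCl, imidazole, 0 °C → rt
Reagents that add atoms: tert-butyldimethylsilyl chloride (CC(C)(C)[Si](C)(C)Cl)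
Why: Enantioselective Kornblum–DeLaMare rearrangement, in which the chiral base removes one of the two enantiotopic bridgehead hydrogens and sets C6 (R), followed by silylation of the sensitive γ-hydroxy enone in the same pot.

Step 3
Reactants: 4 (R)-4-[(tert-butyldimethylsilyl)oxy]cyclohex-2-en-1-one, 5 isopropenylmagnesium bromide, 6 allyl iodide
Product: 8 (2R,3S,4R)-2-allyl-4-[(tert-butyldimethylsilyl)oxy]-3-(prop-1-en-2-yl)cyclohexan-1-one, via bromomagnesium enolate 7 (not isolated)
Conditions: CuBr·SMe2 (20 mol %), THF, −78 °C; then HMPA, −78 → −20 °C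
Reagents that add atoms: none
Why: Copper-catalysed conjugate addition anti to the 4-silyloxy group sets C5, and alkylation of the resulting enolate trans to the new isopropenyl group sets C1 (three-component coupling, all-equatorial product).

Step 4
Reactants: 8 (2R,3S,4R)-2-allyl-4-[(tert-butyldimethylsilyl)oxy]-3-(prop-1-en-2-yl)cyclohexan-1-one
Product: 9 (3aR,7R,7aS)-7-[(tert-butyldimethylsilyl)oxy]-1-methyl-3,3a,5,6,7,7a-hexahydro-4H-inden-4-one
Conditions: Grubbs II (3 mol %), CH2Cl2, 40 °C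
Reagents that add atoms: none
Why: Ring-closing metathesis of the allyl and isopropenyl groups forms the trisubstituted C3=C4 cyclopentene, with the trans ring fusion already fixed in step 3.

Step 5
Reactants: 9 (3aR,7R,7aS)-7-[(tert-butyldimethylsilyl)oxy]-1-methyl-3,3a,5,6,7,7a-hexahydro-4H-inden-4-one
Product: 11 (3aR,5R,7R,7aS)-7-[(tert-butyldimethylsilyl)oxy]-5-hydroxy-1-methyl-3,3a,5,6,7,7a-hexahydro-4H-inden-4-one, via potassium enolate 10 (not isolated)
Conditions: KHMDS, THF, −78 °C; then 2-(phenylsulfonyl)-3-phenyloxaziridine, −78 °C; aq. NH4Cl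
Reagents that add atoms: 2-(phenylsulfonyl)-3-phenyloxaziridine (O=S(=O)(N1OC1c1ccccc1)c1ccccc1)
Why: Kinetic deprotonation at the less substituted C9 and Davis enolate hydroxylation, in which stereoelectronically preferred axial attack on the conformationally locked enolate should give the axial 9α-alcohol (C9 R).

Step 6
Reactants: 11 (3aR,5R,7R,7aS)-7-[(tert-butyldimethylsilyl)oxy]-5-hydroxy-1-methyl-3,3a,5,6,7,7a-hexahydro-4H-inden-4-one
Product: 12 (3aR,5R,7R,7aS)-7-[(tert-butyldimethylsilyl)oxy]-1-methyl-4-oxo-3a,4,5,6,7,7a-hexahydro-3H-inden-5-yl acetate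
Conditions: Ac2O, pyridine, DMAP (cat.), CH2Cl2, 0 °C
Reagents that add atoms: acetic anhydride (CC(=O)OC(C)=O)
Why: Acylation of the secondary α-hydroxy ketone installs the C9 acetate of the target without touching the stereocentre.

Step 7
Reactants: 12 (3aR,5R,7R,7aS)-7-[(tert-butyldimethylsilyl)oxy]-1-methyl-4-oxo-3a,4,5,6,7,7a-hexahydro-3H-inden-5-yl acetate
Product: 13 (3aR,5R,7R,7aS)-7-[(tert-butyldimethylsilyl)oxy]-1-methyl-4-methylidene-3a,4,5,6,7,7a-hexahydro-3H-inden-5-yl acetate
Conditions: Zn, CH2Br2, TiCl4, THF/CH2Cl2, 0 °C → rt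
Reagents that add atoms: dibromomethane (BrCBr)
Why: Takai–Lombardo methylenation is non-basic and ketone-selective, so the hindered C10 ketone becomes the exocyclic methylene while the acetate, the silyl ether and the epimerisable C1 and C9 centres are preserved.

Step 8
Reactants: 13 (3aR,5R,7R,7aS)-7-[(tert-butyldimethylsilyl)oxy]-1-methyl-4-methylidene-3a,4,5,6,7,7a-hexahydro-3H-inden-5-yl acetate
Product: 14 (3aR,5R,7R,7aS)-7-hydroxy-1-methyl-4-methylidene-3a,4,5,6,7,7a-hexahydro-3H-inden-5-yl acetate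
Conditions: HF·pyridine, pyridine, THF, 0 °C → rt
Reagents that add atoms: none
Why: Fluoride-mediated Si–O cleavage frees the C6 alcohol under buffered conditions that leave the allylic acetate and both alkenes intact.

Step 9
Reactants: 14 (3aR,5R,7R,7aS)-7-hydroxy-1-methyl-4-methylidene-3a,4,5,6,7,7a-hexahydro-3H-inden-5-yl acetate
Product: 15 (3aR,5R,7aS)-1-methyl-4-methylidene-7-oxo-3a,4,5,6,7,7a-hexahydro-3H-inden-5-yl acetate
Conditions: Dess–Martin periodinane, NaHCO3, CH2Cl2, 0 °C; used at once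
Reagents that add atoms: none
Why: Buffered Dess–Martin oxidation gives the C6 ketone under neutral conditions, which avoids epimerisation at C5, conjugation of the β,γ-alkene and β-elimination of the C9 acetate.

Step 10
Reactants: 16 3-methylbut-2-enal, 17 hydroxyacetone
Product: 18 (3R,4S)-3,4-dihydroxy-6-methylhept-5-en-2-one
Conditions: O-tert-butyl-L-threonine (20 mol %), NMP, 4 °C (17 in excess)
Reagents that add atoms: none
Why: Primary-amino-acid-catalysed direct syn-aldol reaction, in which the hydrogen-bonded (Z)-enamine of hydroxyacetone adds to the aldehyde carbon of the β,β-disubstituted enal and sets C12 and C13 as the syn diol.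

Step 11
Reactants: 18 (3R,4S)-3,4-dihydroxy-6-methylhept-5-en-2-one
Product: 19 1-[(4R,5S)-2,2-dimethyl-5-(2-methylprop-1-en-1-yl)-1,3-dioxolan-4-yl]ethan-1-one
Conditions: 2,2-dimethoxypropane, PPTS (cat.), CH2Cl2, rt
Reagents that add atoms: 2,2-dimethoxypropane (COC(C)(C)OC)
Why: Acetalisation of the syn diol gives the trans-dioxolane, which blocks retro-aldol and β-elimination in the next step.

Step 12
Reactants: 19 1-[(4R,5S)-2,2-dimethyl-5-(2-methylprop-1-en-1-yl)-1,3-dioxolan-4-yl]ethan-1-one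
Product: 20 (4S,5S)-2,2-dimethyl-4-(2-methylprop-1-en-1-yl)-5-(prop-1-en-2-yl)-1,3-dioxolane
Conditions: Ph3PCH3Br, KOtBu, THF, 0 °C → rt
Reagents that add atoms: methyltriphenylphosphonium bromide (C[P+](c1ccccc1)(c1ccccc1)c1ccccc1.[Br-])
Why: Wittig methylenation turns the methyl ketone into the isopropenyl group (C7=C11), and any base-induced epimerisation at C12 returns to the favoured trans-dioxolane.

Step 13
Reactants: 20 (4S,5S)-2,2-dimethyl-4-(2-methylprop-1-en-1-yl)-5-(prop-1-en-2-yl)-1,3-dioxolane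
Product: 21 (3S,4S)-2,6-dimethylhepta-1,5-diene-3,4-diol
Conditions: AcOH/H2O (4:1), 40 °C
Reagents that add atoms: none
Why: Mild acid hydrolysis of the acetal proceeds through the oxocarbenium ion at the acetal carbon, so the two allylic C–O bonds and their configurations are not disturbed.

Step 14
Reactants: 21 (3S,4S)-2,6-dimethylhepta-1,5-diene-3,4-diol
Product: 22 (3S,4S)-2,6-dimethylhepta-1,5-diene-3,4-diyl diacetate
Conditions: Ac2O, pyridine, DMAP (cat.), CH2Cl2, 0 °C → rt
Reagents that add atoms: acetic anhydride (CC(=O)OC(C)=O)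
Why: Acylation installs the C12 and C13 acetates of the target at a stage where no carbonyl group is present that could trigger β-elimination.

Step 15
Reactants: 22 (3S,4S)-2,6-dimethylhepta-1,5-diene-3,4-diyl diacetate
Product: 24 (2R,3S,4S)-1-hydroxy-2,6-dimethylhept-5-ene-3,4-diyl diacetate, via catechol boronate 23 (not isolated)
Conditions: catecholborane, RhCl(PPh3)3 (3 mol %), THF, 0 °C → rt; then H2O2, pH 7 phosphate buffer, 0 °C
Reagents that add atoms: hydrogen peroxide (OO)
Why: Rhodium-catalysed anti-Markovnikov hydroboration of the 1,1-disubstituted alkene is syn-selective with respect to the allylic acetate (sets C11, R, expected dr about 8:1) and leaves the trisubstituted alkene alone, and buffered oxidation avoids acetyl migration.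

Step 16
Reactants: 24 (2R,3S,4S)-1-hydroxy-2,6-dimethylhept-5-ene-3,4-diyl diacetate
Product: 25 (2S,3S,4S)-2,6-dimethyl-1-oxohept-5-ene-3,4-diyl diacetate
Conditions: Dess–Martin periodinane, NaHCO3, CH2Cl2, 0 °C; used crude
Reagents that add atoms: none
Why: Neutral Dess–Martin oxidation gives the α-branched, β-acetoxy aldehyde without epimerisation at C11 or elimination.

Step 17
Reactants: 25 (2S,3S,4S)-2,6-dimethyl-1-oxohept-5-ene-3,4-diyl diacetate
Product: 26 (2R,3S,4S)-1-[(E)-2-(tert-butyldimethylsilyl)hydrazinylidene]-2,6-dimethylhept-5-ene-3,4-diyl diacetate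
Conditions: TBSNHNHTBS, Sc(OTf)3 (0.01 mol %), neat, 0 °C → rt; volatiles removed in vacuo
Reagents that add atoms: 1,2-bis(tert-butyldimethylsilyl)hydrazine (CC(C)(C)[Si](C)(C)NN[Si](C)(C)C(C)(C)C)
Why: Condensation to the N-silyl hydrazone is neutral and azine-free, so the acetates and the C11 stereocentre survive and a clean diazoalkane precursor results.

Step 18
Reactants: 26 (2R,3S,4S)-1-[(E)-2-(tert-butyldimethylsilyl)hydrazinylidene]-2,6-dimethylhept-5-ene-3,4-diyl diacetate, 15 (3aR,5R,7aS)-1-methyl-4-methylidene-7-oxo-3a,4,5,6,7,7a-hexahydro-3H-inden-5-yl acetate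
Product: 28 (2R,3S,4S)-2-[(3aS,5S,7R,8aR)-7-acetoxy-3-methyl-8-methylidene-4-oxo-1,3a,4,5,6,7,8,8a-octahydroazulen-5-yl]-6-methylhept-5-ene-3,4-diyl diacetate, via diazoalkane 27 (not isolated)
Conditions: PhIF2, 2-chloropyridine, CH2Cl2, −78 °C, cold filtration through basic alumina; then 15, Sc(OTf)3 (10 mol %), t-Bu-PyBox (12 mol %, antipode chosen to give 28), toluene, −78 °C
Reagents that add atoms: none
Why: Proposed new method: a bulky chiral PyBox–Sc(III) Lewis acid activates the C6 ketone, the non-stabilised diazo carbon C7 adds along the equatorial trajectory (the axial C9 acetate screens the other one), the catalyst selects the diazo face so that the C11 branch sits anti to the Sc-bound oxygen and N2+ anti to the C6–C8 bond, and the less substituted C8 then shifts from C6 to C7 with loss of N2 and inversion at C7, which expands the six-membered ring to the seven-membered ring, joins the two fragments and sets C7 (S, side chain β); the closest known reaction type is the Sc(OTf)3-catalysed diazoalkane–ketone homologation (Tiffeneau–Demjanov-type ring expansion) with aryl- and simple alkyl-diazomethanes, not yet shown under catalyst control for an α-branched, oxygenated alkyl diazomethane that creates an α-tertiary centre in a fragment coupling.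

Step 19
Reactants: 28 (2R,3S,4S)-2-[(3aS,5S,7R,8aR)-7-acetoxy-3-methyl-8-methylidene-4-oxo-1,3a,4,5,6,7,8,8a-octahydroazulen-5-yl]-6-methylhept-5-ene-3,4-diyl diacetate
Product: 29 (2R,3S,4S)-2-[(3aS,4R,5S,7R,8aR)-7-acetoxy-4-hydroxy-3-methyl-8-methylidene-1,3a,4,5,6,7,8,8a-octahydroazulen-5-yl]-6-methylhept-5-ene-3,4-diyl diacetate
Conditions: NaBH4, CeCl3·7H2O, MeOH, −40 °C
Reagents that add atoms: none
Why: Luche reduction, in which hydride is expected to approach the C6 carbonyl from the α-face, anti to the β-oriented C7 side chain (as in reductions of 2-alkylcycloalkanones to cis-alcohols), giving the 6β-alcohol (R) while the three acetates and the alkenes are untouched at low temperature.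

**Compound list**
1 | cyclohexa-1,3-diene | C1=CC=CCC1 | starting material
2 | 2,3-dioxabicyclo[2.2.2]oct-5-ene (meso) | C1=C[C@H]2CC[C@@H]1OO2 | intermediate
3 | (R)-4-hydroxycyclohex-2-en-1-one | O=C1CC[C@@H](O)C=C1 | intermediate
4 | (R)-4-[(tert-butyldimethylsilyl)oxy]cyclohex-2-en-1-one | O=C1CC[C@@H](O[Si](C)(C)C(C)(C)C)C=C1 | intermediate
5 | isopropenylmagnesium bromide | C=C(C)[Mg]Br | starting material
6 | allyl iodide | C=CCI | starting material
7 | bromomagnesium (3S,4R)-4-[(tert-butyldimethylsilyl)oxy]-3-(prop-1-en-2-yl)cyclohex-1-en-1-olate | Br[Mg]OC1=C[C@@H](C(C)=C)[C@H](O[Si](C)(C)C(C)(C)C)CC1 | intermediate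
8 | (2R,3S,4R)-2-allyl-4-[(tert-butyldimethylsilyl)oxy]-3-(prop-1-en-2-yl)cyclohexan-1-one | O=C1CC[C@@H](O[Si](C)(C)C(C)(C)C)[C@H](C(C)=C)[C@H]1CC=C | intermediate
9 | (3aR,7R,7aS)-7-[(tert-butyldimethylsilyl)oxy]-1-methyl-3,3a,5,6,7,7a-hexahydro-4H-inden-4-one (trans-fused) | O=C1CC[C@@H](O[Si](C)(C)C(C)(C)C)[C@@H]2C(C)=CC[C@@H]12 | intermediate
10 | potassium (3aR,7R,7aS)-7-[(tert-butyldimethylsilyl)oxy]-1-methyl-3a,6,7,7a-tetrahydro-3H-inden-4-olate | [K+].[O-]C1=CC[C@@H](O[Si](C)(C)C(C)(C)C)[C@@H]2C(C)=CC[C@@H]12 | intermediate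
11 | (3aR,5R,7R,7aS)-7-[(tert-butyldimethylsilyl)oxy]-5-hydroxy-1-methyl-3,3a,5,6,7,7a-hexahydro-4H-inden-4-one | O=C1[C@H](O)C[C@@H](O[Si](C)(C)C(C)(C)C)[C@@H]2C(C)=CC[C@@H]12 | intermediate
12 | (3aR,5R,7R,7aS)-7-[(tert-butyldimethylsilyl)oxy]-1-methyl-4-oxo-3a,4,5,6,7,7a-hexahydro-3H-inden-5-yl acetate | O=C1[C@H](OC(C)=O)C[C@@H](O[Si](C)(C)C(C)(C)C)[C@@H]2C(C)=CC[C@@H]12 | intermediate
13 | (3aR,5R,7R,7aS)-7-[(tert-butyldimethylsilyl)oxy]-1-methyl-4-methylidene-3a,4,5,6,7,7a-hexahydro-3H-inden-5-yl acetate | C=C1[C@H](OC(C)=O)C[C@@H](O[Si](C)(C)C(C)(C)C)[C@@H]2C(C)=CC[C@@H]12 | intermediate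
14 | (3aR,5R,7R,7aS)-7-hydroxy-1-methyl-4-methylidene-3a,4,5,6,7,7a-hexahydro-3H-inden-5-yl acetate | C=C1[C@H](OC(C)=O)C[C@@H](O)[C@@H]2C(C)=CC[C@@H]12 | intermediate
15 | (3aR,5R,7aS)-1-methyl-4-methylidene-7-oxo-3a,4,5,6,7,7a-hexahydro-3H-inden-5-yl acetate | C=C1[C@H](OC(C)=O)CC(=O)[C@@H]2C(C)=CC[C@@H]12 | intermediate
16 | 3-methylbut-2-enal (prenal) | CC(C)=CC=O | starting material
17 | hydroxyacetone | CC(=O)CO | starting material
18 | (3R,4S)-3,4-dihydroxy-6-methylhept-5-en-2-one | CC(=O)[C@H](O)[C@H](C=C(C)C)O | intermediate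
19 | 1-[(4R,5S)-2,2-dimethyl-5-(2-methylprop-1-en-1-yl)-1,3-dioxolan-4-yl]ethan-1-one | CC(=O)[C@@H]1OC(C)(C)O[C@H]1C=C(C)C | intermediate
20 | (4S,5S)-2,2-dimethyl-4-(2-methylprop-1-en-1-yl)-5-(prop-1-en-2-yl)-1,3-dioxolane | C=C(C)[C@@H]1OC(C)(C)O[C@H]1C=C(C)C | intermediate
21 | (3S,4S)-2,6-dimethylhepta-1,5-diene-3,4-diol | C=C(C)[C@H](O)[C@H](C=C(C)C)O | intermediate
22 | (3S,4S)-2,6-dimethylhepta-1,5-diene-3,4-diyl diacetate | C=C(C)[C@H](OC(C)=O)[C@H](C=C(C)C)OC(C)=O | intermediate
23 | 2-[(2R,3S,4S)-3,4-diacetoxy-2,6-dimethylhept-5-en-1-yl]-1,3,2-benzodioxaborole | c1ccc2OB(C[C@@H](C)[C@H](OC(C)=O)[C@H](C=C(C)C)OC(C)=O)Oc2c1 | intermediate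
24 | (2R,3S,4S)-1-hydroxy-2,6-dimethylhept-5-ene-3,4-diyl diacetate | OC[C@@H](C)[C@H](OC(C)=O)[C@H](C=C(C)C)OC(C)=O | intermediate
25 | (2S,3S,4S)-2,6-dimethyl-1-oxohept-5-ene-3,4-diyl diacetate | O=C[C@@H](C)[C@H](OC(C)=O)[C@H](C=C(C)C)OC(C)=O | intermediate
26 | (2R,3S,4S)-1-[(E)-2-(tert-butyldimethylsilyl)hydrazinylidene]-2,6-dimethylhept-5-ene-3,4-diyl diacetate | CC(C)(C)[Si](C)(C)N/N=C/[C@@H](C)[C@H](OC(C)=O)[C@H](C=C(C)C)OC(C)=O | intermediate
27 | (2R,3S,4S)-1-diazo-2,6-dimethylhept-5-ene-3,4-diyl diacetate | [N-]=[N+]=C[C@@H](C)[C@H](OC(C)=O)[C@H](C=C(C)C)OC(C)=O | intermediate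
28 | (2R,3S,4S)-2-[(3aS,5S,7R,8aR)-7-acetoxy-3-methyl-8-methylidene-4-oxo-1,3a,4,5,6,7,8,8a-octahydroazulen-5-yl]-6-methylhept-5-ene-3,4-diyl diacetate | C=C1[C@H](OC(C)=O)C[C@@H]([C@@H](C)[C@H](OC(C)=O)[C@H](C=C(C)C)OC(C)=O)C(=O)[C@@H]2C(C)=CC[C@@H]12 | intermediate
29 | (2R,3S,4S)-2-[(3aS,4R,5S,7R,8aR)-7-acetoxy-4-hydroxy-3-methyl-8-methylidene-1,3a,4,5,6,7,8,8a-octahydroazulen-5-yl]-6-methylhept-5-ene-3,4-diyl diacetate (CNP0194318.1) | C=C1[C@H](OC(C)=O)C[C@@H]([C@@H](C)[C@H](OC(C)=O)[C@H](C=C(C)C)OC(C)=O)[C@@H](O)[C@@H]2C(C)=CC[C@@H]12 | target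

**Step count**
Total: 19 steps. Longest linear sequence: 11 steps (steps 1–9, 18, 19); the side-chain branch is steps 10–17.

**Three steps most likely to fail**

Step 18 (ring expansion, the proposed new step). Risks are C5 instead of C8 migration, the wrong C7 epimer, and decomposition of the secondary diazoalkane. The fallback uses known reaction types and replaces diazoalkane insertion by an amine-based Tiffeneau–Demjanov ring expansion; it sets out from aldehyde 25 and ketone 15. Condensation of 25 with (S)-tert-butanesulfinamide (CuSO4, CH2Cl2) gives the N-sulfinyl imine F1. Samarium diiodide-mediated aza-pinacol cross-coupling of F1 with 15 (THF, t-BuOH, −78 °C) gives the β-hydroxy sulfinamide F2, in which the auxiliary controls the C7–N centre. HCl in MeOH at 0 °C removes the sulfinyl group and gives the amino alcohol F3. Diazotisation of F3 (NaNO2, aqueous AcOH, 0 °C) triggers the 1,2-shift of the less substituted C8 with inversion at C7 and comes back to the route at 28.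

Step 10 (aldol with an enal acceptor). Prenal may react sluggishly or self-condense through its dienamine. The fallback changes to a Lewis-acid aldol and sets out from 16. A tin(II) triflate/chiral diamine-promoted Mukaiyama aldol of 16 with (Z)-2-(tert-butyldimethylsilyloxy)-1-(ethylthio)-1-(trimethylsilyloxy)ethene gives the syn thioester F4. Me2CuLi converts F4 into the methyl ketone F5. HF·pyridine removes the silyl group and comes back to the route at 18.

Step 5 (facial selectivity of the C9 hydroxylation). If the oxaziridine attacks the enolate from the β-face, the fallback sets out from 9 and accepts the epimeric equatorial alcohol F6 from the same hydroxylation. A Mitsunobu esterification of F6 with acetic acid (PPh3, DIAD, toluene, 0 °C) inverts C9 and comes back to the route at 12, so step 6 is skipped.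

**Further compounds**
F1 | step 18 | (2R,3S,4S)-1-{(E)-[(S)-tert-butanesulfinyl]imino}-2,6-dimethylhept-5-ene-3,4-diyl diacetate | CC(C)(C)[S@](=O)/N=C/[C@@H](C)[C@H](OC(C)=O)[C@H](C=C(C)C)OC(C)=O
F2 | step 18 | β-hydroxy sulfinamide from F1 and 15 (C6 tertiary alcohol with axial OH, C7–N centre R, sulfur S) | C=C1[C@H](OC(C)=O)C[C@@](O)([C@H](N[S@@](=O)C(C)(C)C)[C@@H](C)[C@H](OC(C)=O)[C@H](C=C(C)C)OC(C)=O)[C@@H]2C(C)=CC[C@@H]12
F3 | step 18 | β-amino alcohol from F2 (C6 tertiary alcohol, C7 primary amine, R at C7) | C=C1[C@H](OC(C)=O)C[C@@](O)([C@H](N)[C@@H](C)[C@H](OC(C)=O)[C@H](C=C(C)C)OC(C)=O)[C@@H]2C(C)=CC[C@@H]12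
F4 | step 10 | S-ethyl (2R,3S)-2-[(tert-butyldimethylsilyl)oxy]-3-hydroxy-5-methylhex-4-enethioate | CCSC(=O)[C@H](O[Si](C)(C)C(C)(C)C)[C@H](C=C(C)C)O
F5 | step 10 | (3R,4S)-3-[(tert-butyldimethylsilyl)oxy]-4-hydroxy-6-methylhept-5-en-2-one | CC(=O)[C@H](O[Si](C)(C)C(C)(C)C)[C@H](C=C(C)C)O
F6 | step 5 | (3aR,5S,7R,7aS)-7-[(tert-butyldimethylsilyl)oxy]-5-hydroxy-1-methyl-3,3a,5,6,7,7a-hexahydro-4H-inden-4-one | O=C1[C@@H](O)C[C@@H](O[Si](C)(C)C(C)(C)C)[C@@H]2C(C)=CC[C@@H]12
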